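Assumption: semisystematic labdane and eudesmane numbering is used (the ether bond is C15–O–C4′), and (E)-geranylacetone and (+)-β-eudesmol are bought as single isomers.

**Retrosynthetic overview**
1. Key disconnection: the C15–O ether bond, made by Williamson etherification of the allylic bromide of methyl isocupressate with the 4α-alkoxide of O11-silylated cryptomeridiol; two deprotections finish the synthesis.
2. Eudesmane half: (+)-β-eudesmol already has both rings; O11 silylation, then Markovnikov hydration of the exocyclic alkene sets C4′.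
3. Labdane side chain: the 13E allylic alcohol comes from a terminal alkyne by methylalumination and hydroxymethylation.
4. Labdane rings: ring A and then ring B form in one enantioselective oxidative radical bicyclisation of an acyclic α-methyl β-keto ester (sets C4, C5, C9, C10); C3 is then deoxygenated.
5. Acyclic precursor: (E)-geranylacetone (alkyne formation, allylic oxidation, bromination) joined to the dianion of methyl 2-methylacetoacetate.

**Route**

Step 1
Reactants: 1 (5E)-6,10-dimethylundeca-5,9-dien-2-one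
Product: 4 (5E)-6,10-dimethylundeca-5,9-dien-1-yne, via enol diethyl phosphate 2 (not isolated), via lithium acetylide 3 (not isolated)
Conditions: LiN(i-Pr)2 (1.05 equiv), THF, −78 °C; ClP(O)(OEt)2, −78 → 25 °C; LiN(i-Pr)2 (2.3 equiv), −78 → 25 °C; H2O
Reagents that add atoms: none
Why: The kinetic terminal enolate is trapped as its enol phosphate and eliminated with excess amide base (Negishi conversion of a methyl ketone into a terminal alkyne); no stereocentre is formed and the 5E alkene is untouched.

Step 2
Reactants: 4 (5E)-6,10-dimethylundeca-5,9-dien-1-yne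
Product: 5 (2E,6E)-2,6-dimethylundeca-2,6-dien-10-yn-1-ol
Conditions: SeO2 (0.2 equiv), t-BuOOH (3 equiv), salicylic acid (0.1 equiv), CH2Cl2, 25 °C
Reagents that add atoms: SeO2 (oxygen relay) O=[Se]=O; tert-butyl hydroperoxide (terminal oxygen source) CC(C)(C)OO
Why: SeO2-catalysed allylic oxidation (ene reaction then [2,3]-shift) attacks the E-methyl of the terminal isopropylidene group and gives the E allylic alcohol; the internal alkene and the alkyne react more slowly.

Step 3
Reactants: 5 (2E,6E)-2,6-dimethylundeca-2,6-dien-10-yn-1-ol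
Product: 6 (2E,6E)-1-bromo-2,6-dimethylundeca-2,6-dien-10-yne
Conditions: CBr4, PPh3, CH2Cl2, −20 → 0 °C
Reagents that add atoms: carbon tetrabromide BrC(Br)(Br)Br
Why: Appel bromination converts the primary allylic alcohol into the bromide under neutral conditions with retention of the E geometry.

Step 4
Reactants: 6 (2E,6E)-1-bromo-2,6-dimethylundeca-2,6-dien-10-yne; 7 methyl 2-methyl-3-oxobutanoate
Product: 9 methyl (6E,10E)-2,6,10-trimethyl-3-oxopentadeca-6,10-dien-14-ynoate, via acetoacetate dianion 8 (not isolated)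
Conditions: 7 (1.5 equiv), NaH, THF, 0 °C; n-BuLi, 0 °C; then 6, 0 °C; H2O
Reagents that add atoms: none
Why: β-Keto ester dianion γ-alkylation: the terminal carbanion of 8 displaces the allylic bromide faster than it deprotonates the alkyne; C2 stays racemic, which does not matter because it becomes the radical centre in step 5.

Step 5
Reactants: 9 methyl (6E,10E)-2,6,10-trimethyl-3-oxopentadeca-6,10-dien-14-ynoate
Product: 10 methyl 3-oxo-15,16-dinorlabd-8(17)-en-13-yn-19-oate
Conditions: Yb(OTf)3 (1.1 equiv), (S,S)-i-Pr-pybox (1.2 equiv), 4 Å MS, CF3CH2OH, 25 °C; then Mn(OAc)3·2H2O (2.2 equiv), Cu(OAc)2/2,2′-bipyridine (1:1, 1.0 equiv), −20 °C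
Reagents that add atoms: none
Why: Proposed new method: the β-keto ester is held by two-point chelation on a chiral Yb(OTf)3–pybox Lewis acid, so one-electron oxidation by trivalent manganese gives a chelated planar radical with one face shielded; 6-endo attack on the first alkene from the open face sets C4 with the ester axial, the chair–chair cascade relays this to the trans ring fusion (5α-H, 10β-CH3) and the equatorial C9 chain, and bipyridine-ligated divalent copper (which cannot strip the pybox) oxidises the C8 radical to the exocyclic alkene before it can add to the alkyne; the closest known chemistry is the racemic Mn(OAc)3/Cu(OAc)2 oxidative polyene cyclisation of α-methyl β-keto esters, its stereochemical tightening by Yb(OTf)3-type Lewis acids, and chiral-Lewis-acid-controlled atom-transfer radical cyclisations of α-halo β-keto esters; the pybox antipode that gives the required series is fixed by screening.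

Step 6
Reactants: 10 methyl 3-oxo-15,16-dinorlabd-8(17)-en-13-yn-19-oate
Product: 12 methyl 15,16-dinorlabd-8(17)-en-13-yn-19-oate, via tosylhydrazone 11 (not isolated)
Conditions: TsNHNH2, EtOH, 75 °C; evaporate; catecholborane, CHCl3, 0 °C; NaOAc·3H2O, 60 °C
Reagents that add atoms: none
Why: Tosylhydrazone formation and catecholborane reduction (Caglioti–Kabalka deoxygenation) remove the hindered C3 ketone without strong acid or base, so the exocyclic alkene, the alkyne and the ester survive; no stereocentre changes.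

Step 7
Reactants: 12 methyl 15,16-dinorlabd-8(17)-en-13-yn-19-oate
Product: 15 methyl (13E)-15-hydroxylabda-8(17),13-dien-19-oate, via alkenyldimethylalane 13 (not isolated), via lithium alkenylalanate 14 (not isolated)
Conditions: AlMe3 (2.5 equiv), Cp2ZrCl2 (0.25 equiv), (CH2Cl)2, 25 °C; evaporate; n-BuLi, THF, −78 °C; (CH2O)n, −78 → 25 °C; H2O
Reagents that add atoms: trimethylaluminium C[Al](C)C; formaldehyde (as paraformaldehyde) C=O
Why: Zirconium-catalysed methylalumination (Negishi carboalumination) adds CH3 and Al syn across the terminal alkyne with Al at the terminus, and the alanate is hydroxymethylated with retention, which fixes the 13E alkene; the exocyclic alkene and the hindered axial ester are inert.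

Step 8
Reactants: 15 methyl (13E)-15-hydroxylabda-8(17),13-dien-19-oate
Product: 16 methyl (13E)-15-bromolabda-8(17),13-dien-19-oate
Conditions: CBr4, PPh3, CH2Cl2, −20 °C
Reagents that add atoms: carbon tetrabromide BrC(Br)(Br)Br
Why: Appel bromination of the primary allylic alcohol at low temperature keeps the 13E geometry and leaves the ester and the exocyclic alkene alone.

Step 9
Reactants: 17 (+)-β-eudesmol
Product: 18 11-(triethylsilyloxy)eudesm-4(15)-ene
Conditions: Et3SiOTf, 2,6-lutidine, CH2Cl2, −78 → 0 °C
Reagents that add atoms: triethylsilyl trifluoromethanesulfonate CC[Si](CC)(CC)OS(=O)(=O)C(F)(F)F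
Why: Silyl triflate silylation masks the only hydroxyl (tertiary O11) before the second tertiary alcohol is created, so the two can be told apart later.

Step 10
Reactants: 18 11-(triethylsilyloxy)eudesm-4(15)-ene
Product: 20 11-(triethylsilyloxy)eudesman-4α-ol, via organomercurial 19 (not isolated)
Conditions: Hg(OAc)2, THF/H2O (1:1), 25 °C; then 3 M NaOH, NaBH4, 0 °C
Reagents that add atoms: water O
Why: Markovnikov oxymercuration–demercuration: water opens the mercurinium ion at C4′ from the α (equatorial) face, away from the 1,3-diaxial C10′ methyl, giving the 4α-alcohol with axial 4β-methyl (the cryptomeridiol configuration).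

Step 11
Reactants: 16 methyl (13E)-15-bromolabda-8(17),13-dien-19-oate; 20 11-(triethylsilyloxy)eudesman-4α-ol
Product: 22 methyl (13E)-15-{[11-(triethylsilyloxy)eudesman-4α-yl]oxy}labda-8(17),13-dien-19-oate, via potassium alkoxide 21 (not isolated)
Conditions: 20 (1.5 equiv), KH, 18-crown-6 (0.1 equiv), THF, 0 → 25 °C; then 16, 0 → 25 °C
Reagents that add atoms: none
Why: Williamson etherification: the potassium tertiary alkoxide displaces the primary allylic bromide by SN2 at C15, so the C4′ configuration and the 13E alkene are retained; excess alkoxide and crown ether favour substitution over elimination.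

Step 12
Reactants: 22 methyl (13E)-15-{[11-(triethylsilyloxy)eudesman-4α-yl]oxy}labda-8(17),13-dien-19-oate
Product: 24 (13E)-15-[(11-hydroxyeudesman-4α-yl)oxy]labda-8(17),13-dien-19-oic acid, via sodium carboxylate 23 (not isolated)
Conditions: NaSEt, DMF, 100 °C; then HF·pyridine, THF, 0 → 25 °C
Reagents that add atoms: none
Why: Thiolate SN2 demethylation attacks the O-methyl carbon of the hindered axial ester, and fluoride then cleaves the tertiary silyl ether; the allyl tert-alkyl ether and both alkenes tolerate these conditions and no stereocentre is touched.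

**Compound list**
1 | (5E)-6,10-dimethylundeca-5,9-dien-2-one, (E)-geranylacetone | CC(C)=CCC/C(C)=C/CCC(C)=O | starting material
2 | diethyl (5E)-6,10-dimethylundeca-1,5,9-trien-2-yl phosphate | C=C(OP(=O)(OCC)OCC)CC/C=C(\C)CCC=C(C)C | intermediate
3 | lithium (5E)-6,10-dimethylundeca-5,9-dien-1-yn-1-ide | [Li+].[C-]#CCC/C=C(\C)CCC=C(C)C | intermediate
4 | (5E)-6,10-dimethylundeca-5,9-dien-1-yne | C#CCC/C=C(\C)CCC=C(C)C | intermediate
5 | (2E,6E)-2,6-dimethylundeca-2,6-dien-10-yn-1-ol | OC/C(C)=C/CC/C(C)=C/CCC#C | intermediate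
6 | (2E,6E)-1-bromo-2,6-dimethylundeca-2,6-dien-10-yne | BrC/C(C)=C/CC/C(C)=C/CCC#C | intermediate
7 | methyl 2-methyl-3-oxobutanoate (methyl 2-methylacetoacetate) | COC(=O)C(C)C(C)=O | starting material
8 | sodium lithium 2,4-dianion of methyl 2-methyl-3-oxobutanoate | [Na+].[Li+].[CH2-]C(=O)[C-](C)C(=O)OC | intermediate
9 | methyl (6E,10E)-2,6,10-trimethyl-3-oxopentadeca-6,10-dien-14-ynoate; C2 racemic and labile | COC(=O)C(C)C(=O)CC/C(C)=C/CC/C(C)=C/CCC#C | intermediate
10 | methyl 3-oxo-15,16-dinorlabd-8(17)-en-13-yn-19-oate; trans-decalin with 5α-H, 9α-H, 10β-CH3, 4α-CH3 and axial 4β-CO2CH3; C9 carries CH2CH2C≡CH | C=C1CC[C@@H]2[C@](C)(CCC(=O)[C@]2(C)C(=O)OC)[C@H]1CCC#C | intermediate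
11 | C3 p-toluenesulfonylhydrazone of 10 | C=C1CC[C@@H]2[C@](C)(CC/C(=N\NS(=O)(=O)c3ccc(C)cc3)[C@]2(C)C(=O)OC)[C@H]1CCC#C | intermediate
12 | methyl 15,16-dinorlabd-8(17)-en-13-yn-19-oate; stereocentres as in 10 | C=C1CC[C@@H]2[C@](C)(CCC[C@]2(C)C(=O)OC)[C@H]1CCC#C | intermediate
13 | methyl (13E)-14-(dimethylalumanyl)-15-norlabda-8(17),13-dien-19-oate | C=C1CC[C@@H]2[C@](C)(CCC[C@]2(C)C(=O)OC)[C@H]1CC/C(C)=C/[Al](C)C | intermediate
14 | lithium butyl(dimethyl)alanate of 13 | [Li+].C=C1CC[C@@H]2[C@](C)(CCC[C@]2(C)C(=O)OC)[C@H]1CC/C(C)=C/[Al-](C)(C)CCCC | intermediate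
15 | methyl (13E)-15-hydroxylabda-8(17),13-dien-19-oate (methyl isocupressate) | C=C1CC[C@@H]2[C@](C)(CCC[C@]2(C)C(=O)OC)[C@H]1CC/C(C)=C/CO | intermediate
16 | methyl (13E)-15-bromolabda-8(17),13-dien-19-oate | C=C1CC[C@@H]2[C@](C)(CCC[C@]2(C)C(=O)OC)[C@H]1CC/C(C)=C/CBr | intermediate
17 | (+)-β-eudesmol, eudesm-4(15)-en-11-ol; trans-decalin with 5α-H, 10β-CH3 and equatorial 7β-C(CH3)2OH | C=C1CCC[C@]2(C)CC[C@@H](C(C)(C)O)C[C@H]21 | starting material
18 | 11-(triethylsilyloxy)eudesm-4(15)-ene | C=C1CCC[C@]2(C)CC[C@@H](C(C)(C)O[Si](CC)(CC)CC)C[C@H]21 | intermediate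
19 | 15-(acetoxymercurio)-11-(triethylsilyloxy)eudesman-4α-ol | O[C@]1(C[Hg]OC(C)=O)CCC[C@]2(C)CC[C@@H](C(C)(C)O[Si](CC)(CC)CC)C[C@H]21 | intermediate
20 | 11-(triethylsilyloxy)eudesman-4α-ol (cryptomeridiol 11-triethylsilyl ether; 4α-OH, axial 4β-CH3) | O[C@]1(C)CCC[C@]2(C)CC[C@@H](C(C)(C)O[Si](CC)(CC)CC)C[C@H]21 | intermediate
21 | potassium 4α-alkoxide of 20 | [K+].[O-][C@]1(C)CCC[C@]2(C)CC[C@@H](C(C)(C)O[Si](CC)(CC)CC)C[C@H]21 | intermediate
22 | methyl (13E)-15-{[11-(triethylsilyloxy)eudesman-4α-yl]oxy}labda-8(17),13-dien-19-oate | C=C1CC[C@@H]2[C@](C)(CCC[C@]2(C)C(=O)OC)[C@H]1CC/C(C)=C/CO[C@]1(C)CCC[C@]2(C)CC[C@@H](C(C)(C)O[Si](CC)(CC)CC)C[C@H]21 | intermediate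
23 | sodium (13E)-15-{[11-(triethylsilyloxy)eudesman-4α-yl]oxy}labda-8(17),13-dien-19-oate | [Na+].C=C1CC[C@@H]2[C@](C)(CCC[C@]2(C)C(=O)[O-])[C@H]1CC/C(C)=C/CO[C@]1(C)CCC[C@]2(C)CC[C@@H](C(C)(C)O[Si](CC)(CC)CC)C[C@H]21 | intermediate
24 | (13E)-15-[(11-hydroxyeudesman-4α-yl)oxy]labda-8(17),13-dien-19-oic acid | C=C1CC[C@@H]2[C@](C)(CCC[C@]2(C)C(=O)O)[C@H]1CC/C(C)=C/CO[C@]1(C)CCC[C@]2(C)CC[C@@H](C(C)(C)O)C[C@H]21 | target

**Totals**
Total step count: 12. Longest linear sequence: 10 steps (steps 1–8, 11, 12).

**Steps most likely to fail**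

Step 5 (the proposed new step). The risks are low enantioselectivity from unbound radical, and endocyclic alkene or alkyne-trapped by-products. The fallback sets out from 9 and comes back at 10. Compound 9 is cyclised under the established racemic conditions (Mn(OAc)3·2H2O, Cu(OAc)2, AcOH, 25 °C, no chiral Lewis acid). This gives 10 as a 1:1 mixture with its mirror image, the ent-keto ester F1. The two are separated by preparative chromatography on a chiral stationary phase, and 10 continues into step 6.

Step 6. The C3 ketone sits next to the quaternary C4 and may form the tosylhydrazone slowly or incompletely. The fallback sets out from 10 and comes back at 12. NaBH4 in MeOH reduces the ketone to the equatorial 3β-alcohol F2. NaH, CS2 and then MeI convert it into the S-methyl xanthate F3. Bu3SnH with AIBN in toluene at 80 °C (Barton–McCombie deoxygenation) then gives 12; the stannane is added slowly so that the xanthate outcompetes the alkyne for tin radicals.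

Step 11. The hindered tertiary alkoxide may eliminate HBr from 16 to give the 12,14-diene instead of substituting. The fallback sets out from 15 and 20 and comes back at 22. Compound 15 is acetylated (Ac2O, pyridine, DMAP) to the allylic acetate F4. Compound 20 is treated with Et2Zn in THF to give the ethylzinc alkoxide F5. Pd(OAc)2 with 2-(di-tert-butylphosphino)biphenyl (zerovalent palladium formed in situ) then catalyses allylic substitution, with the zinc alkoxide attacking the CH2 terminus of the π-allyl complex to give 22. The E/Z ratio must be checked, because the π-allyl intermediate can isomerise.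

**Further compounds**
F1 | step 5 | enantiomer of 10, methyl ent-3-oxo-15,16-dinorlabd-8(17)-en-13-yn-19-oate | C=C1CC[C@H]2[C@@](C)(CCC(=O)[C@@]2(C)C(=O)OC)[C@@H]1CCC#C
F2 | step 6 | methyl 3β-hydroxy-15,16-dinorlabd-8(17)-en-13-yn-19-oate | C=C1CC[C@@H]2[C@](C)(CC[C@H](O)[C@]2(C)C(=O)OC)[C@H]1CCC#C
F3 | step 6 | methyl 3β-[(methylsulfanyl)carbothioyloxy]-15,16-dinorlabd-8(17)-en-13-yn-19-oate | C=C1CC[C@@H]2[C@](C)(CC[C@H](OC(=S)SC)[C@]2(C)C(=O)OC)[C@H]1CCC#C
F4 | step 11 | methyl (13E)-15-acetoxylabda-8(17),13-dien-19-oate | C=C1CC[C@@H]2[C@](C)(CCC[C@]2(C)C(=O)OC)[C@H]1CC/C(C)=C/COC(C)=O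
F5 | step 11 | ethylzinc 4α-alkoxide of 20 | CC[Zn]O[C@]1(C)CCC[C@]2(C)CC[C@@H](C(C)(C)O[Si](CC)(CC)CC)C[C@H]21
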